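**Assumption:** the side chain is numbered as a farnesyl chain (C1 = OCH2, C9 and C10 = the secondary carbinols, C11 = the tertiary carbinol), and geranyl acetate, 2-methylbut-3-yn-2-ol and 5,7-dihydroxycoumarin are taken as commercial.

## Retrosynthetic overview

1. Last bonds made are C10–O and C11–O: a hydroxyl-directed osmylation (OsO4·TMEDA) of a (9R)-allylic alcohol must pick the 10,11-alkene out of three trisubstituted alkenes and set C10 from C9. This is the key step; no asymmetric dihydroxylation and no pre-oxidised farnesyl chain is used.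
2. C9 stereocentre: CBS reduction of the 9-ketone, which is the Meyer–Schuster isomer of a tertiary propargylic alcohol.
3. C8–C9: copper-acetylide SN2 coupling of a C10 allylic bromide (SeO2 oxidation of geranyl acetate, then Appel) with the C5 alkynol.
4. C1–O(aryl): Mitsunobu etherification at the enyne-diol stage, where only one hydroxyl can react.
5. Rings: none is formed; the coumarin bicycle is bought intact.

## Route

**Step 1**
Reactants: 1 geranyl acetate, (2E)-3,7-dimethylocta-2,6-dien-1-yl acetate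
Product: 2 (2E,6E)-8-hydroxy-3,7-dimethylocta-2,6-dien-1-yl acetate
Conditions: SeO2 (0.1 equiv), t-BuOOH (70 % aq., 3 equiv), salicylic acid (0.1 equiv), CH2Cl2, rt
Reagents that add atoms: tert-butyl hydroperoxide, CC(C)(C)OO; selenium dioxide, SeO2, O=[Se]=O (catalytic oxygen carrier)
Why: SeO2/t-BuOOH allylic oxidation (ene reaction, then [2,3]-sigmatropic shift) attacks the E-methyl group of the electron-rich terminal alkene, because the 2,3-alkene is deactivated by the allylic acetate; no stereocentre is formed and the new 6E geometry follows from the mechanism.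

**Step 2**
Reactants: 2 (2E,6E)-8-hydroxy-3,7-dimethylocta-2,6-dien-1-yl acetate
Product: 3 (2E,6E)-8-bromo-3,7-dimethylocta-2,6-dien-1-yl acetate
Conditions: CBr4, PPh3, CH2Cl2, 0 °C
Reagents that add atoms: carbon tetrabromide, BrC(Br)(Br)Br
Why: Appel reaction; the oxyphosphonium of a primary allylic alcohol is displaced by bromide in an SN2 sense without allylic transposition, and the acetate is inert.

**Step 3**
Reactants: 3 (2E,6E)-8-bromo-3,7-dimethylocta-2,6-dien-1-yl acetate; 4 2-methylbut-3-yn-2-ol (1.5 equiv)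
Product: 6 (2E,6E)-3,7,11-trimethyldodeca-2,6-dien-9-yne-1,11-diol, via enynol acetate 5 (not isolated)
Conditions: CuI (20 mol %), K2CO3 (2 equiv), DMF, Ar, rt; then MeOH, rt
Reagents that add atoms: none
Why: Copper-acetylide allylic alkylation; the acetylide attacks the unhindered primary C8 (SN2, not SN2' at the substituted C6), so the skipped enyne keeps the 6E alkene, and K2CO3/MeOH transesterification then frees the primary alcohol in the same flask.

**Step 4**
Reactants: 6 (2E,6E)-3,7,11-trimethyldodeca-2,6-dien-9-yne-1,11-diol; 7 5,7-dihydroxycoumarin (1.5 equiv)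
Product: 8 5-hydroxy-7-{[(2E,6E)-11-hydroxy-3,7,11-trimethyldodeca-2,6-dien-9-yn-1-yl]oxy}-2H-chromen-2-one
Conditions: PPh3, DIAD, THF, 0 °C to rt
Reagents that add atoms: none
Why: Mitsunobu etherification; only the primary allylic hydroxyl of 6 is activated (the tertiary propargylic one is inert), and the more acidic, less hindered 7-OH of 7 is the preferred pronucleophile, with SN2 displacement keeping the 2E alkene.

**Step 5**
Reactants: 8 5-hydroxy-7-{[(2E,6E)-11-hydroxy-3,7,11-trimethyldodeca-2,6-dien-9-yn-1-yl]oxy}-2H-chromen-2-one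
Product: 9 5-hydroxy-7-{[(2E,6E)-3,7,11-trimethyl-9-oxododeca-2,6,10-trien-1-yl]oxy}-2H-chromen-2-one
Conditions: Ph3PAuNTf2 (2 mol %), MeOH (1 equiv), toluene, rt
Reagents that add atoms: none
Why: Gold-catalysed Meyer–Schuster rearrangement (formal 1,3-hydroxyl shift of the tertiary propargylic alcohol, then tautomerisation) puts the carbonyl on C9 and gives the 10,11-enone; C11 carries two methyls so no alkene geometry arises, and the neutral conditions keep the 6,7-alkene out of conjugation.

**Step 6**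
Reactants: 9 5-hydroxy-7-{[(2E,6E)-3,7,11-trimethyl-9-oxododeca-2,6,10-trien-1-yl]oxy}-2H-chromen-2-one
Product: 10 5-hydroxy-7-{[(2E,6E,9R)-9-hydroxy-3,7,11-trimethyldodeca-2,6,10-trien-1-yl]oxy}-2H-chromen-2-one
Conditions: (S)-2-methyl-CBS-oxazaborolidine (0.5 equiv), catecholborane (3 equiv), toluene/CH2Cl2, −78 °C
Reagents that add atoms: none
Why: Corey–Bakshi–Shibata reduction; the (S)-oxazaborolidine binds the ketone with the alkenyl group as the large substituent and delivers hydride to give the 9R carbinol (the same sense as acetophenone to (R)-1-phenylethanol), strictly 1,2 and without touching the lactone.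

**Step 7**
Reactants: 10 5-hydroxy-7-{[(2E,6E,9R)-9-hydroxy-3,7,11-trimethyldodeca-2,6,10-trien-1-yl]oxy}-2H-chromen-2-one
Product: 12 5-hydroxy-7-{[(2E,6E,9R,10S)-9,10,11-trihydroxy-3,7,11-trimethyldodeca-2,6-dien-1-yl]oxy}-2H-chromen-2-one (target), via osmate ester 11 (not isolated)
Conditions: OsO4 (1.05 equiv), TMEDA (1.1 equiv), CH2Cl2, −78 °C; then ethylenediamine, rt
Reagents that add atoms: osmium tetroxide, OsO4, O=[Os](=O)(=O)=O (both new oxygen atoms); TMEDA, CN(C)CCN(C)C (ligand in 11 only, lost again)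
Why: Donohoe hydrogen-bond-directed dihydroxylation; the C9 hydroxyl binds an oxo ligand of OsO4·TMEDA and hands it to the adjacent 10,11-alkene rather than to the 2,3- or 6,7-alkene, on the hydroxyl face of the A(1,3)-minimised conformer (C9–H eclipsing the Z-methyl on C11), so O10 ends syn (threo) to O9, which is 10S from 9R, and ethylenediamine then releases the triol from hexavalent osmium.

## Compound list

1 | geranyl acetate, (2E)-3,7-dimethylocta-2,6-dien-1-yl acetate | C/C(=C\COC(C)=O)CCC=C(C)C | starting material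
2 | (2E,6E)-8-hydroxy-3,7-dimethylocta-2,6-dien-1-yl acetate | C/C(=C\COC(C)=O)CC/C=C(\C)CO | intermediate
3 | (2E,6E)-8-bromo-3,7-dimethylocta-2,6-dien-1-yl acetate | C/C(=C\COC(C)=O)CC/C=C(\C)CBr | intermediate
4 | 2-methylbut-3-yn-2-ol | CC(C)(O)C#C | starting material
5 | (2E,6E)-11-hydroxy-3,7,11-trimethyldodeca-2,6-dien-9-yn-1-yl acetate (enynol acetate) | C/C(=C\COC(C)=O)CC/C=C(\C)CC#CC(C)(C)O | intermediate (not isolated)
6 | (2E,6E)-3,7,11-trimethyldodeca-2,6-dien-9-yne-1,11-diol | C/C(=C\CO)CC/C=C(\C)CC#CC(C)(C)O | intermediate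
7 | 5,7-dihydroxycoumarin, 5,7-dihydroxy-2H-chromen-2-one | Oc1cc(O)c2ccc(=O)oc2c1 | starting material
8 | 5-hydroxy-7-{[(2E,6E)-11-hydroxy-3,7,11-trimethyldodeca-2,6-dien-9-yn-1-yl]oxy}-2H-chromen-2-one | C/C(=C\COc1cc(O)c2ccc(=O)oc2c1)CC/C=C(\C)CC#CC(C)(C)O | intermediate
9 | 5-hydroxy-7-{[(2E,6E)-3,7,11-trimethyl-9-oxododeca-2,6,10-trien-1-yl]oxy}-2H-chromen-2-one | C/C(=C\COc1cc(O)c2ccc(=O)oc2c1)CC/C=C(\C)CC(=O)C=C(C)C | intermediate
10 | 5-hydroxy-7-{[(2E,6E,9R)-9-hydroxy-3,7,11-trimethyldodeca-2,6,10-trien-1-yl]oxy}-2H-chromen-2-one | C/C(=C\COc1cc(O)c2ccc(=O)oc2c1)CC/C=C(\C)C[C@@H](O)C=C(C)C | intermediate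
11 | cyclic 10,11-osmate ester of 12 (hexavalent osmium, dioxo), TMEDA chelate | C/C(=C\COc1cc(O)c2ccc(=O)oc2c1)CC/C=C(\C)C[C@@H](O)[C@H](O[Os]3(=O)=O)C(C)(C)O3.CN(C)CCN(C)C | intermediate (not isolated)
12 | 5-hydroxy-7-{[(2E,6E,9R,10S)-9,10,11-trihydroxy-3,7,11-trimethyldodeca-2,6-dien-1-yl]oxy}-2H-chromen-2-one | C/C(=C\COc1cc(O)c2ccc(=O)oc2c1)CC/C=C(\C)C[C@@H](O)[C@H](O)C(C)(C)O | target

## Step count and risks

Total steps: 7. Longest linear sequence: 7 steps (1 → 2 → 3 → 6 → 8 → 9 → 10 → 12); the route is fully linear, with 4 and 7 entering as bought building blocks.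

**Step 7 (directed osmylation).** The reagent could also be delivered to the homoallylic 6,7-alkene, or be held by the phenol, and the syn/anti ratio on an acyclic substrate is not guaranteed. The fallback sets out from 10 and returns at 12. The hydroxyl-directed epoxidation with VO(acac)2 (cat.) and t-BuOOH in CH2Cl2 at 0 °C touches only the allylic-alcohol alkene and, for an A(1,3)-strained substrate, favours the threo epoxy alcohol, 5-hydroxy-7-{[(2E,6E,9R)-9-[(2S)-3,3-dimethyloxiran-2-yl]-9-hydroxy-3,7-dimethylnona-2,6-dien-1-yl]oxy}-2H-chromen-2-one F1. Dilute HClO4 in THF/H2O at 0 °C then opens the epoxide with water at the tertiary C11, so the C10–O bond and its configuration are kept, and 12 results.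

**Step 5 (Meyer–Schuster rearrangement).** The skipped enyne, the free phenol and the β,γ-unsaturated ketone product (which can slip into conjugation) all make the gold step uncertain. The fallback sets out from 8 and returns at 9 and hydrates the alkyne through silicon instead. Trans-hydrosilylation with (EtO)3SiH and [Cp*Ru(MeCN)3]PF6 (cat.) in CH2Cl2 places silicon on C9, distal to the hydroxyl, and gives 5-hydroxy-7-{[(2E,6E,9Z)-11-hydroxy-3,7,11-trimethyl-9-(triethoxysilyl)dodeca-2,6,9-trien-1-yl]oxy}-2H-chromen-2-one F2. Tamao–Fleming oxidation (H2O2, KF, KHCO3, THF/MeOH) converts it into the aldol-type ketone 5-hydroxy-7-{[(2E,6E)-11-hydroxy-3,7,11-trimethyl-9-oxododeca-2,6-dien-1-yl]oxy}-2H-chromen-2-one F3. The tertiary hydroxyl is then eliminated with catalytic p-TsOH in CH2Cl2 at rt to give 9.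

**Step 4 (Mitsunobu regioselectivity).** The 5-OH of 7 can compete, and bis-alkylation is possible. The fallback sets out from 6 and returns at 8 and closes the lactone ring last, so the substitution pattern is fixed by symmetry. Diol 6 is coupled (PPh3, DIAD, THF, 0 °C) with commercial 2,4,6-trihydroxybenzaldehyde, whose 4-OH is the most acidic and is not hydrogen-bonded to the aldehyde, to give 2,6-dihydroxy-4-{[(2E,6E)-11-hydroxy-3,7,11-trimethyldodeca-2,6-dien-9-yn-1-yl]oxy}benzaldehyde F4. One equivalent of (triphenylphosphoranylidene)ketene, Ph3P=C=C=O, in toluene at 90 °C acylates one of the two equivalent ortho hydroxyls and closes the pyranone by intramolecular Wittig olefination, giving 8.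

## Further compounds

F1 | step 7 | 5-hydroxy-7-{[(2E,6E,9R)-9-[(2S)-3,3-dimethyloxiran-2-yl]-9-hydroxy-3,7-dimethylnona-2,6-dien-1-yl]oxy}-2H-chromen-2-one | C/C(=C\COc1cc(O)c2ccc(=O)oc2c1)CC/C=C(\C)C[C@@H](O)[C@@H]3OC3(C)C
F2 | step 5 | 5-hydroxy-7-{[(2E,6E,9Z)-11-hydroxy-3,7,11-trimethyl-9-(triethoxysilyl)dodeca-2,6,9-trien-1-yl]oxy}-2H-chromen-2-one | C/C(=C\COc1cc(O)c2ccc(=O)oc2c1)CC/C=C(\C)C/C(=C/C(C)(C)O)[Si](OCC)(OCC)OCC
F3 | step 5 | 5-hydroxy-7-{[(2E,6E)-11-hydroxy-3,7,11-trimethyl-9-oxododeca-2,6-dien-1-yl]oxy}-2H-chromen-2-one | C/C(=C\COc1cc(O)c2ccc(=O)oc2c1)CC/C=C(\C)CC(=O)CC(C)(C)O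
F4 | step 4 | 2,6-dihydroxy-4-{[(2E,6E)-11-hydroxy-3,7,11-trimethyldodeca-2,6-dien-9-yn-1-yl]oxy}benzaldehyde | C/C(=C\COc1cc(O)c(C=O)c(O)c1)CC/C=C(\C)CC#CC(C)(C)O
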